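The numbers of this flask were chosen freely; what happens was integrated by code.

Follow catalyst intermediate A. Solid substrate dissolves to starting material, starting material loads free catalyst into A, A turns reversibly into catalyst intermediate B, and B releases target and free catalyst. Two A also pair reversibly into resting dimer, an off-cycle form of the catalyst, while protic impurity quenches starting material on the side.

common to all: solid substrate 10 mM; protic impurity 5.00 mM; free catalyst 0.13 mM; time 20 h

|  | temperature |
|---|---|
| north-west | 10 °C |
| south-east | −5 °C |
| north-east | 25 °C |

1. which flask leads in amount of target, in percent of the solid substrate charged ("all alike" within 1.5 percentage points) (north-west / south-east / north-east / all alike)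
2. how much target is there at the end, in percent of the solid substrate charged: north-west
3. how much target is there at the end, in percent of the solid substrate charged: south-east
4. how much target is there at the end, in percent of the solid substrate charged: north-east

- percentages count the solid substrate that a species holds: one resting dimer counts as two
- for a step with 2 of a species take k times the square, and two of it per event
- solid, in amounts per volume of the solution: solid substrate
- all constants are for 25 °C and move with temperature by the activation energies and enthalpies
- at the start none of the solid substrate is in solution
- what has only dissolved of solid substrate counts as not reacted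

    catalyst intermediate A ⇌ catalyst intermediate B (K1 = 2.8, k1 = 0.012 s⁻¹, Ea1 = 87.0 kJ mol⁻¹, ΔH1 = 23.0 kJ mol⁻¹)
    starting material + protic impurity → quenched substrate (k2 = 0.0021 L mol⁻¹ s⁻¹, Ea2 = 47.0 kJ mol⁻¹)
    starting material + free catalyst → catalyst intermediate A (k3 = 1.0 L mol⁻¹ s⁻¹, Ea3 = 44.0 kJ mol⁻¹)
    solid substrate ⇌ starting material, rate k4*(cs4 - [starting material]) while solid is left; crystals form when [starting material] > cs4 (cs4 = 0.50 mM, k4 = 9.3 × 10⁻⁴ s⁻¹)
    catalyst intermediate A + catalyst intermediate A ⇌ resting dimer (K5 = 1.6 × 10⁵ L mol⁻¹, k5 = 13 L mol⁻¹ s⁻¹, Ea5 = 36.0 kJ mol⁻¹, ΔH5 = −37.0 kJ mol⁻¹)
    catalyst intermediate B → free catalyst + target (k6 = 0.0021 s⁻¹, Ea6 = 78.0 kJ mol⁻¹)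
    (constants at 25 °C)

First ask where the catalyst stands. Divide rates and time drops out: in a steady round each form passes the same flow, so each stands in proportion to the time a turn spends there. Take the turnover constant κ as the inverse of two times added, the forward time from A to B and the release time of B divided by the equilibrium constant between them. North-east gives 14.2 h⁻¹.

Then B per A is κ over the release constant, and free catalyst per A is κ over the loading constant times the solubility. With A itself, that makes L = 10.8 in north-east. Let w be the share of the catalyst charge standing as A, and let D be 2 times the dimer constant times the catalyst charge, counting two A in each resting dimer: D = 41.6 in north-east. Make the shares sum to one: L times w, plus D times w squared. Solve it: north-east has w = 7.25 %.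

Now multiply κ, w and the ratio of catalyst charge to solid charge. This is the hourly yield, the part of the solid charge turned into target per hour: 0.0134 h⁻¹ in north-east.

Move each constant to temperature and repeat. North-west gives κ = 1.79 h⁻¹, L = 4.81, D = 91.7, w = 8.14 % and an hourly yield of 0.00190 h⁻¹. South-east gives κ = 0.176 h⁻¹, L = 2.50, D = 221, w = 6.19 % and an hourly yield of 1.42 × 10⁻⁴ h⁻¹.

Next ask whether the dimer balance arrives in time. Its break-up time, the dimer constant over the forming constant, is 3.42 h in north-east, 16.3 h in north-west and 92.2 h in south-east. South-east runs for 20 h, so it stays short of balance, with more A than w says. Read its yield as low, and north-west's too, where the two times lie close.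

Last, check the solid in north-east: draw over full dissolving power is 0.0800, so starting material stays near solubility.

My reckoning puts north-east ahead. Over 20 h it gives 3.80 % for north-west, 0.283 % for south-east and 26.8 % for north-east.

The forecast also names north-east, with 4.5 % (3.8 % to 5.3 %) for north-west, 0.6 % (0.45 % to 0.75 %) for south-east and 25.5 % (23 % to 28 %) for north-east. For the two colder flasks it says “dimer formation is slow, so I stepped the pools by hand”, and there its south-east figure stands above mine.

The simulation gives north-east in the lead: 4.57 % for north-west, 0.572 % for south-east, 25.7 % for north-east. South-east held 76.1 % of its catalyst as resting dimer at 20.0 h and 84.5 % at 200 h. Its hourly yield carried over 200 h gives 2.83 %, and south-east then holds 3.18 % of target.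

Try a flask like north-west kept at 35 °C: κ = 50.0 h⁻¹, L = 19.0, D = 25.6, w = 4.94 %, so its hourly yield is 0.0321 h⁻¹ and 20 h gives 64.2 %. The computed flask holds 54.5 % of target.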